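The cyclohexene (C1 bears CH2OBz, C2 is the vinylic CH, C3 OMe, C4 OH, C5 OBz, C6 OH) is cut at C2–C3 and C5–C6 into two achiral three-carbon pieces that already carry every oxygen substituent: a Z β-silyl enal (C2, C1, C6 with the CH2OBz branch) and the silyl enol ether of an α-keto dimethyl acetal (C3, C4 as ketone, C5). The key step exploits this pairing in one flask: a catalytic enantioselective Mukaiyama aldol makes C5–C6 and sets C6; enol silylation and acetal ionisation then give an alkoxy-oxyallyl cation that the vinylsilane captures, making C2–C3. C3, C5 and later C4 are relayed from C6; the C3 methoxy group is the residue of the acetal.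

Key step: step 5

Assumption: the (acyloxy)borane from (2R,3R)-tartaric acid is taken to direct silyl enol ethers to the Re face of aldehydes, so the (2S,3S)-tartaric acid-derived catalyst is written for the required Si-face attack on 2.
Ring positions in the text are numbered as in the target, whatever the locants of the systematic names.

Step 1
Reactants: 1 prop-2-yn-1-yl benzoate
Product: 2 (2Z)-3-[dimethyl(phenyl)silyl]-2-formylprop-2-en-1-yl benzoate
Conditions: PhMe2SiH (1.1 equiv), CO (20 atm), Rh4(CO)12 (0.5 mol %), Et3N (5 mol %), toluene, 80 °C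
Reagents that add atoms: dimethyl(phenyl)silane C[SiH](C)c1ccccc1; carbon monoxide [C-]#[O+]
Why: Rhodium-catalysed silylformylation of a terminal alkyne places silicon on the terminal carbon and the formyl group on the internal carbon by syn addition, so silicon and CHO should end cis (Z), the geometry the later ring closure needs.

Step 2
Reactants: 3 1,1-dimethoxypropan-2-one
Product: 4 1-bromo-3,3-dimethoxypropan-2-one
Conditions: Br2 (1.0 equiv), MeOH, 0 → 20 °C
Reagents that add atoms: bromine BrBr
Why: Acid-catalysed α-bromination of a methyl ketone in methanol should occur at the methyl group, because the other α-carbon is the hindered, inductively deactivated acetal carbon, and methanol keeps the acetal intact.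

Step 3
Reactants: 4 1-bromo-3,3-dimethoxypropan-2-one
Product: 5 3,3-dimethoxy-2-oxopropyl benzoate
Conditions: PhCO2K (1.2 equiv), DMF, 20 °C
Reagents that add atoms: potassium benzoate [K+].[O-]C(=O)c1ccccc1
Why: SN2 displacement of a primary α-bromo ketone by a carboxylate, accelerated by the adjacent carbonyl group.

Step 4
Reactants: 5 3,3-dimethoxy-2-oxopropyl benzoate
Product: 6 (1Z)-3,3-dimethoxy-2-[(trimethylsilyl)oxy]prop-1-en-1-yl benzoate
Conditions: Me3SiCl (1.5 equiv, present before the base), LiN(SiMe3)2 (1.05 equiv), THF, −78 °C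
Reagents that add atoms: chlorotrimethylsilane C[Si](C)(C)Cl
Why: Kinetic enolisation at the only CH2 group with an internal silyl quench (silyl enol ether formation) should give the Z enol ether because lithium bridges the two oxygens, and the in situ trap should outrun benzoyl migration.

Step 5
Reactants: 2 (2Z)-3-[dimethyl(phenyl)silyl]-2-formylprop-2-en-1-yl benzoate; 6 (1Z)-3,3-dimethoxy-2-[(trimethylsilyl)oxy]prop-1-en-1-yl benzoate
Product: 10 (2R,5R,6R)-6-(benzoyloxy)-4-[(benzoyloxy)methyl]-5-hydroxy-2-methoxycyclohex-3-en-1-one, via aldol silyl ether 7 (not isolated), via bis-silyl enol ether 8 (not isolated), via cyclic silyl enol ether 9 (not isolated)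
Conditions: (2S,3S)-2-O-(2,6-diisopropoxybenzoyl)tartaric acid/BH3·THF (20 mol %), EtCN, −78 °C; then Et3N (3 equiv), Me3SiOTf (2.2 equiv), CH2Cl2, −78 → −30 °C; then AcOH, −78 °C; aq. citric acid, THF, 0 °C
Reagents that add atoms: none
Why: Proposed new method: the (acyloxy)borane catalyses a Mukaiyama aldol of 6 with the formyl group of 2 (C5–C6 bond, 7), Et3N/Me3SiOTf then turn the ketone into silyl enol ether 8, whose allylic acetal ionises with loss of MeOSiMe3 to a 1-methoxy-2-silyloxyallyl cation that is attacked at its methoxy terminus by the silicon-bearing carbon of the vinylsilane (C2–C3 bond), and loss of the silyl group from the β-silyl cation gives 9, which is protonated to 10 on work-up. The closest known reaction types are the catalytic enantioselective Mukaiyama aldol, the generation of alkoxy-oxyallyl cations from silyl enol ethers of α-keto acetals for (4+3) cycloadditions, and vinylsilane-terminated cation cyclisation; untested are their union in one flask and the capture of such a cation by a vinylsilane. The ring closes in the 6-endo mode with respect to the alkene, which the β-silicon effect enforces and the Z vinylsilane permits, because ipso substitution with retention puts the new bond cis to C6 across the C1=C2 bond. C6 is set by the catalyst (Si-face attack on the aldehyde); C3 is set in the ring closure, where allylic 1,2-strain holds the C6 silyloxy group in a flagpole position of the boat-like cyclohexa-1,4-diene so that the methoxy group should end trans to it; C5 is set by protonation of 9 anti to that silyloxy group, which puts the benzoate cis to it and makes the syn/anti outcome of the aldol irrelevant. The step needs the aldehyde to be consumed before any acetal ionises, which is secured by adding Me3SiOTf only after the boron-catalysed aldol, and it needs ionisation of the acetal and not of the doubly allylic C6 silyl ether, which the much easier loss of methoxide to silicon at low temperature should secure.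

Step 6
Reactants: 10 (2R,5R,6R)-6-(benzoyloxy)-4-[(benzoyloxy)methyl]-5-hydroxy-2-methoxycyclohex-3-en-1-one
Product: 11 [(3R,4R,5R,6R)-5-(benzoyloxy)-4,6-dihydroxy-3-methoxycyclohex-1-en-1-yl]methyl benzoate
Conditions: Me4NBH(OAc)3 (5 equiv), MeCN–AcOH (1:1), −30 °C
Reagents that add atoms: none
Why: Hydroxyl-directed triacetoxyborohydride reduction (Evans–Saksena reduction): the pseudo-axial C6 hydroxyl binds boron and delivers hydride to its own face of the C4 ketone, so the new C4 hydroxyl should be anti to the C6 hydroxyl, that is cis to the C3 methoxy group and trans to the C5 benzoate.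

Compound list
1 | prop-2-yn-1-yl benzoate | C#CCOC(=O)c1ccccc1 | starting material
2 | (2Z)-3-[dimethyl(phenyl)silyl]-2-formylprop-2-en-1-yl benzoate | O=C/C(COC(=O)c1ccccc1)=C\[Si](C)(C)c1ccccc1 | intermediate
3 | 1,1-dimethoxypropan-2-one | CC(=O)C(OC)OC | starting material
4 | 1-bromo-3,3-dimethoxypropan-2-one | BrCC(=O)C(OC)OC | intermediate
5 | 3,3-dimethoxy-2-oxopropyl benzoate | COC(OC)C(=O)COC(=O)c1ccccc1 | intermediate
6 | (1Z)-3,3-dimethoxy-2-[(trimethylsilyl)oxy]prop-1-en-1-yl benzoate | COC(OC)/C(O[Si](C)(C)C)=C/OC(=O)c1ccccc1 | intermediate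
7 | (1Z,3R,4RS)-2-[(benzoyloxy)methyl]-1-[dimethyl(phenyl)silyl]-6,6-dimethoxy-5-oxo-3-[(trimethylsilyl)oxy]hex-1-en-4-yl benzoate (aldol silyl ether, both epimers at the benzoyloxy carbon) | C[Si](C)(c1ccccc1)/C=C(/COC(=O)c1ccccc1)[C@@H](O[Si](C)(C)C)C(OC(=O)c1ccccc1)C(=O)C(OC)OC | intermediate
8 | (1Z,3R,4Z)-2-[(benzoyloxy)methyl]-1-[dimethyl(phenyl)silyl]-6,6-dimethoxy-3,5-bis[(trimethylsilyl)oxy]hexa-1,4-dien-4-yl benzoate (bis-silyl enol ether) | C[Si](C)(c1ccccc1)/C=C(/COC(=O)c1ccccc1)[C@@H](O[Si](C)(C)C)/C(OC(=O)c1ccccc1)=C(/O[Si](C)(C)C)C(OC)OC | intermediate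
9 | (3R,6R)-5-[(benzoyloxy)methyl]-3-methoxy-2,6-bis[(trimethylsilyl)oxy]cyclohexa-1,4-dien-1-yl benzoate (cyclic silyl enol ether) | CO[C@@H]1C=C(COC(=O)c2ccccc2)[C@@H](O[Si](C)(C)C)C(OC(=O)c2ccccc2)=C1O[Si](C)(C)C | intermediate
10 | (2R,5R,6R)-6-(benzoyloxy)-4-[(benzoyloxy)methyl]-5-hydroxy-2-methoxycyclohex-3-en-1-one | CO[C@@H]1C=C(COC(=O)c2ccccc2)[C@@H](O)[C@@H](OC(=O)c2ccccc2)C1=O | intermediate
11 | [(3R,4R,5R,6R)-5-(benzoyloxy)-4,6-dihydroxy-3-methoxycyclohex-1-en-1-yl]methyl benzoate | CO[C@@H]1C=C(COC(=O)c2ccccc2)[C@@H](O)[C@@H](OC(=O)c2ccccc2)[C@@H]1O | target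

Total step count: 6. Longest linear sequence: 5 steps (3 → 4 → 5 → 6 → 10 → 11).

Steps most likely to fail

Step 5 (Proposed new method). The aldol may show poor facial control on the hindered enal. In the second stage the cation may form slowly or at the wrong site (ionisation of the doubly allylic silyl ether in place of the acetal) or may oligomerise before the ring closes. The vinylsilane may be lost by protodesilylation, and the β,γ-unsaturated hydroxy ketone may aromatise by β-elimination during work-up. The fallback uses known reactions only, makes the two bonds in separate flasks, reduces the ketone before the ring is closed and installs the C5 benzoate last. It sets out from 5 and 2 and returns at 11. Methanolysis of 5 (K2CO3, MeOH, 0 °C) gives 1-hydroxy-3,3-dimethoxypropan-2-one F1. A D-proline-catalysed direct aldol of this α-hydroxy ketone with 2 (DMSO, 20 °C; enamine aldol, anti-diol) should give the (3R,4R) anti-diol ketone F2. Reduction with Me4NBH(OAc)3 (MeCN–AcOH, −30 °C) should give the 1,3-anti triol F3, and Me3SiCl/imidazole gives its tris(trimethylsilyl) ether F4. SnCl4 (CH2Cl2, −78 °C; vinylsilane-terminated cyclisation of a dimethyl acetal) and acidic work-up should then give the cyclohexene triol F5, from which any C3 epimer is removed. Finally Bu2SnO, then BzCl, should benzoylate the equatorial oxygen of the cis-diol (C5) to give 11.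

Step 6. The C6 hydroxyl may be lost by β-elimination with aromatisation under the acidic hydride conditions, a benzoyl group may migrate, or non-directed hydride attack may give the C4 epimer. The fallback replaces the external hydride by an intramolecular hydride transfer of the Tishchenko type; it sets out from 10 and returns at 11. Acetaldehyde with Sc(OTf)3 (10 mol %) in THF at −10 °C (Evans–Tishchenko reduction) should convert 10, through its hemiacetal, into the 1,3-anti diol monoacetate, the 6-O-acetyl derivative of 11 F6. Mg(OMe)2 in MeOH at 0 °C then removes the acetate, which reacts well before the benzoates.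

Step 4. The benzoyl group may migrate or be cleaved at the enolate stage, enolisation may stray to the acetal carbon, and the labile enol ether may be lost on isolation. The fallback carries C5 as a silyl ether, which cannot migrate, and introduces the benzoate after the ring is made; it sets out from 5 and returns at 10. Methanolysis of 5 (K2CO3, MeOH, 0 °C) gives the hydroxy ketone F1 described above, and Me3SiCl/Et3N converts it into the enediol ether (Z)-3,3-dimethoxy-1,2-bis[(trimethylsilyl)oxy]prop-1-ene F7. F7 is used in place of 6 under the conditions of step 5 and should give, after work-up, the 5,6-diol ketone F8. BzCl with 2,4,6-collidine at −40 °C should then acylate the more acidic, equatorial C5 hydroxyl next to the ketone to give 10.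

Further compounds
F1 | step 5 | 1-hydroxy-3,3-dimethoxypropan-2-one | OCC(=O)C(OC)OC
F2 | step 5 | [(2Z,3R,4R)-2-{[dimethyl(phenyl)silyl]methylidene}-3,4-dihydroxy-6,6-dimethoxy-5-oxohexyl] benzoate (anti-diol ketone) | C[Si](C)(c1ccccc1)/C=C(/COC(=O)c1ccccc1)[C@@H](O)[C@@H](O)C(=O)C(OC)OC
F3 | step 5 | [(2Z,3R,4R,5S)-2-{[dimethyl(phenyl)silyl]methylidene}-3,4,5-trihydroxy-6,6-dimethoxyhexyl] benzoate (1,3-anti triol) | C[Si](C)(c1ccccc1)/C=C(/COC(=O)c1ccccc1)[C@@H](O)[C@@H](O)[C@H](O)C(OC)OC
F4 | step 5 | tris(trimethylsilyl) ether of F3 | C[Si](C)(c1ccccc1)/C=C(/COC(=O)c1ccccc1)[C@@H](O[Si](C)(C)C)[C@@H](O[Si](C)(C)C)[C@H](O[Si](C)(C)C)C(OC)OC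
F5 | step 5 | [(3R,4S,5R,6R)-4,5,6-trihydroxy-3-methoxycyclohex-1-en-1-yl]methyl benzoate (11 without the C5 benzoyl group) | CO[C@@H]1C=C(COC(=O)c2ccccc2)[C@@H](O)[C@@H](O)[C@@H]1O
F6 | step 6 | 6-O-acetyl derivative of 11 (configuration as in 11 at all four centres) | CO[C@@H]1C=C(COC(=O)c2ccccc2)[C@@H](OC(C)=O)[C@@H](OC(=O)c2ccccc2)[C@@H]1O
F7 | step 4 | (Z)-3,3-dimethoxy-1,2-bis[(trimethylsilyl)oxy]prop-1-ene | COC(OC)/C(O[Si](C)(C)C)=C/O[Si](C)(C)C
F8 | step 4 | (2R,5R,6R)-4-[(benzoyloxy)methyl]-5,6-dihydroxy-2-methoxycyclohex-3-en-1-one | CO[C@@H]1C=C(COC(=O)c2ccccc2)[C@@H](O)[C@@H](O)C1=O
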